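**Plan**
- Retrosynthesis: the chromone C-ring is opened (Algar–Flynn–Oyamada) to a chalcone from aldehyde 16 and acetophenone 17; the dihydrobenzofuran is then cut at O1–C7a and at C3–C3a into dihalide 5 and β-keto ester 8.
- Enabling feature: C2 carries O1 and C3 carries a one-carbon group, so at the β-keto-ester oxidation level C3 is the acidic carbon of a 1,3-dicarbonyl and O1 its enol oxygen. This C,O-dinucleophile matches the adjacent carbons C3a (as C–I) and C7a (as C–Br) of the catechol-type ring.
- Forward order: arene 5 and β-keto ester 8 → furan ring (step 5, as a flat benzofuran) → dearomatised to the dihydrofuran → C3/C5 side chains adjusted → chalcone → pyranone ring → debenzylation.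
- Stereochemistry: C2 (R) comes from a carboxylate-directed asymmetric hydrogenation of the benzofuran C2=C3 bond; C3 is then epimerised through its ester to the thermodynamically preferred trans arrangement, so both C3 epimers converge.

Key step: step 5

Assumption: the antipode of the chiral Ir ligand in step 7 is chosen so that H2 adds to the face giving (2R). Ring locants used throughout are O1, C2, C3, C3a, C4–C7, C7a.

**Step 1**
Reactants: 1 methyl 4-amino-3-hydroxybenzoate
Product: 2 methyl 4-amino-3-(benzyloxy)benzoate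
Conditions: BnBr (1.05 equiv), K2CO3, DMF, rt
Reagents that add atoms: benzyl bromide, BrCc1ccccc1
Why: Williamson O-alkylation, in which the phenoxide is far more nucleophilic than the aniline nitrogen deactivated by the para ester, so the ether should form chemoselectively.

**Step 2**
Reactants: 2 methyl 4-amino-3-(benzyloxy)benzoate
Product: 3 methyl 4-amino-3-(benzyloxy)-5-iodobenzoate
Conditions: NIS (1.05 equiv), TFA (cat.), MeCN, 0 °C → rt
Reagents that add atoms: N-iodosuccinimide, O=C1CCC(=O)N1I
Why: Electrophilic aromatic iodination directed by the amino group, whose para position is blocked by the ester and one ortho position by OBn, so iodine should enter the remaining ortho carbon (the future C3a).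

**Step 3**
Reactants: 3 methyl 4-amino-3-(benzyloxy)-5-iodobenzoate
Product: 5 methyl 3-(benzyloxy)-4-bromo-5-iodobenzoate, via arenediazonium bromide 4 (not isolated)
Conditions: t-BuONO (1.5 equiv), CuBr2 (1.2 equiv), MeCN, 0 → 60 °C
Reagents that add atoms: copper(II) bromide, [Cu+2].[Br-].[Br-] (bromine of 5); tert-butyl nitrite, CC(C)(C)ON=O (second nitrogen of 4 only)
Why: Non-aqueous Sandmeyer bromination, in which diazotisation and copper-mediated bromine transfer to the aryl radical replace NH2 by Br at the future C7a without touching the C–I bond.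

**Step 4**
Reactants: 6 methyl 4-(benzyloxy)-3-methoxybenzoate; 7 tert-butyl acetate
Product: 8 tert-butyl 3-[4-(benzyloxy)-3-methoxyphenyl]-3-oxopropanoate
Conditions: 7 (2.2 equiv), LiHMDS (3.3 equiv), THF, −78 °C → rt; aq. NH4Cl
Reagents that add atoms: none
Why: Crossed Claisen condensation of the lithium enolate of tert-butyl acetate with the non-enolisable benzoate, driven forward by deprotonation of the β-keto ester product.

**Step 5**
Reactants: 5 methyl 3-(benzyloxy)-4-bromo-5-iodobenzoate; 8 tert-butyl 3-[4-(benzyloxy)-3-methoxyphenyl]-3-oxopropanoate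
Product: 10 3-tert-butyl 5-methyl 7-(benzyloxy)-2-[4-(benzyloxy)-3-methoxyphenyl]-1-benzofuran-3,5-dicarboxylate, via C-arylated β-keto ester 9 (not isolated)
Conditions: CuI (10 mol %), K2CO3 (2.5 equiv), THF, 100 °C, sealed tube
Reagents that add atoms: none
Why: K2CO3 generates the copper(I) enolate of 8, whose central carbon is arylated at the C–I bond of 5 (Hurtley-type oxidative addition/reductive elimination at copper) to give 9, and the enol oxygen of 9 then displaces the neighbouring bromide in an intramolecular Ullmann O-arylation, so that C3a–C3 and O1–C7a form in one flask. The closest known reaction type is the CuI-catalysed domino C-arylation/O-arylation of β-keto esters with 1-bromo-2-iodoarenes to 2,3-disubstituted benzofurans. The furan ring closes by 5-exo attack of the enolate oxygen on aryl carbon C7a (exocyclic C–Br bond) through a six-membered cupracycle. No stereocentre is formed, because the planar benzofuran and the C3 ester are oxidation-level helpers that are removed in steps 6–9. The step needs C-arylation at C3a and O-arylation at C7a; this should be secured by the faster reaction of the C–I bond and by the hindered C–Br bond (between OBn and the new substituent) being reached only intramolecularly by the enol oxygen.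

**Step 6**
Reactants: 10 3-tert-butyl 5-methyl 7-(benzyloxy)-2-[4-(benzyloxy)-3-methoxyphenyl]-1-benzofuran-3,5-dicarboxylate
Product: 11 7-(benzyloxy)-2-[4-(benzyloxy)-3-methoxyphenyl]-5-(methoxycarbonyl)-1-benzofuran-3-carboxylic acid
Conditions: TFA/CH2Cl2 (1:4), rt
Reagents that add atoms: none
Why: Acidolysis of the tert-butyl ester (loss of isobutene) frees the C3 acid as directing group, while the methyl ester, the aryl benzyl ethers and the aromatic benzofuran should be stable to TFA at room temperature.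

**Step 7**
Reactants: 11 7-(benzyloxy)-2-[4-(benzyloxy)-3-methoxyphenyl]-5-(methoxycarbonyl)-1-benzofuran-3-carboxylic acid
Product: 12 (2R,3S)-7-(benzyloxy)-2-[4-(benzyloxy)-3-methoxyphenyl]-5-(methoxycarbonyl)-2,3-dihydro-1-benzofuran-3-carboxylic acid (cis)
Conditions: [Ir(cod)(chiral spiro phosphine–oxazoline, SIPHOX type)]BArF (2 mol %), H2 (10–30 atm), Cs2CO3 (0.5 equiv), MeOH, 50 °C; then 1 M HCl
Reagents that add atoms: none
Why: Proposed new method: the C3 carboxylate should bind the cationic iridium hydride and deliver H2 syn across the C2=C3 bond of the weakly aromatic furan ring (formally an α-aryl-β-aryloxy acrylic acid), the chiral pocket selecting the face so that C2 becomes R and C3 is set cis to it; the closest known reaction types are carboxyl-directed Ir asymmetric hydrogenation of tetrasubstituted α,β-unsaturated acids and asymmetric hydrogenation of benzofurans to 2,3-dihydrobenzofurans, neither shown on a 2-aryl-benzofuran-3-carboxylic acid.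

**Step 8**
Reactants: 12 (2R,3S)-7-(benzyloxy)-2-[4-(benzyloxy)-3-methoxyphenyl]-5-(methoxycarbonyl)-2,3-dihydro-1-benzofuran-3-carboxylic acid
Product: 14 dimethyl (2R,3R)-7-(benzyloxy)-2-[4-(benzyloxy)-3-methoxyphenyl]-2,3-dihydro-1-benzofuran-3,5-dicarboxylate (trans), via cis-dimethyl diester 13 (not isolated)
Conditions: MeI (1.5 equiv), K2CO3, DMF, rt; then NaOMe (0.3 equiv), MeOH, rt
Reagents that add atoms: iodomethane, CI
Why: SN2 O-methylation of the carboxylate followed by base-mediated epimerisation at C3 (enolisation α to the ester) should funnel the cis ester to the thermodynamically favoured trans diester, while C2, which has no acidic hydrogen, keeps the configuration set in step 7.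

**Step 9**
Reactants: 14 dimethyl (2R,3R)-7-(benzyloxy)-2-[4-(benzyloxy)-3-methoxyphenyl]-2,3-dihydro-1-benzofuran-3,5-dicarboxylate
Product: 15 [(2R,3S)-7-(benzyloxy)-2-[4-(benzyloxy)-3-methoxyphenyl]-2,3-dihydro-1-benzofuran-3,5-diyl]dimethanol
Conditions: LiAlH4, THF, 0 °C; Rochelle salt work-up
Reagents that add atoms: none
Why: Hydride reduction of both esters to primary alcohols, with the benzyl ethers and the cyclic ether inert and C3 no longer epimerisable once it carries CH2OH.

**Step 10**
Reactants: 15 [(2R,3S)-7-(benzyloxy)-2-[4-(benzyloxy)-3-methoxyphenyl]-2,3-dihydro-1-benzofuran-3,5-diyl]dimethanol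
Product: 16 (2R,3S)-7-(benzyloxy)-2-[4-(benzyloxy)-3-methoxyphenyl]-3-(hydroxymethyl)-2,3-dihydro-1-benzofuran-5-carbaldehyde
Conditions: activated MnO2 (excess), CH2Cl2, rt
Reagents that add atoms: none
Why: Chemoselective MnO2 oxidation, in which only the benzylic aryl-CH2OH at C5 should be oxidised and the aliphatic C3 hydroxymethyl group left untouched.

**Step 11**
Reactants: 16 (2R,3S)-7-(benzyloxy)-2-[4-(benzyloxy)-3-methoxyphenyl]-3-(hydroxymethyl)-2,3-dihydro-1-benzofuran-5-carbaldehyde; 17 1-[2,4-bis(benzyloxy)-6-hydroxyphenyl]ethanone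
Product: 18 (E)-1-[2,4-bis(benzyloxy)-6-hydroxyphenyl]-3-[(2R,3S)-7-(benzyloxy)-2-[4-(benzyloxy)-3-methoxyphenyl]-3-(hydroxymethyl)-2,3-dihydro-1-benzofuran-5-yl]prop-2-en-1-one
Conditions: KOH (50 % aq.), EtOH/THF, rt
Reagents that add atoms: none
Why: Claisen–Schmidt condensation of the acetophenone enolate with the non-enolisable aldehyde and E1cB dehydration to the (E)-chalcone; the free alcohol and the dihydrobenzofuran (no acidic C–H once the ester is gone) should tolerate aqueous KOH.

**Step 12**
Reactants: 18 the chalcone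
Product: 20 5,7-bis(benzyloxy)-2-[(2R,3S)-7-(benzyloxy)-2-[4-(benzyloxy)-3-methoxyphenyl]-3-(hydroxymethyl)-2,3-dihydro-1-benzofuran-5-yl]-3-hydroxy-4H-chromen-4-one, via 3-hydroxyflavanone 19 (not isolated)
Conditions: 30 % H2O2, NaOH (aq.), MeOH/THF, 0 °C → rt
Reagents that add atoms: hydrogen peroxide, OO
Why: Algar–Flynn–Oyamada oxidative cyclisation, in which alkaline H2O2 converts the 2′-hydroxychalcone by 6-endo closure and α-hydroxylation into the 3-hydroxyflavanone, which is dehydrogenated in situ; the para oxygen (O1) on the B ring should favour closure at the β-carbon over aurone formation.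

**Step 13**
Reactants: 20 the tetra-O-benzyl flavonol
Product: 21 2,3-dehydrosilychristin
Conditions: H2 (1 atm), 10 % Pd/C, THF/MeOH, rt, monitored and stopped at full debenzylation
Reagents that add atoms: none
Why: Catalytic hydrogenolysis of the four aryl benzyl ethers, which should be much faster than cleavage of the cyclic secondary benzylic C2–O1 bond or reduction of the chromone C2=C3 bond.

**Compound list**
1 | methyl 4-amino-3-hydroxybenzoate | COC(=O)c1ccc(N)c(O)c1 | starting material
2 | methyl 4-amino-3-(benzyloxy)benzoate | COC(=O)c1ccc(N)c(OCc2ccccc2)c1 | intermediate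
3 | methyl 4-amino-3-(benzyloxy)-5-iodobenzoate | COC(=O)c1cc(I)c(N)c(OCc2ccccc2)c1 | intermediate
4 | 2-(benzyloxy)-6-iodo-4-(methoxycarbonyl)benzenediazonium bromide (not isolated) | COC(=O)c1cc(I)c([N+]#N)c(OCc2ccccc2)c1.[Br-] | intermediate
5 | methyl 3-(benzyloxy)-4-bromo-5-iodobenzoate | COC(=O)c1cc(I)c(Br)c(OCc2ccccc2)c1 | intermediate
6 | methyl 4-(benzyloxy)-3-methoxybenzoate | COC(=O)c1ccc(OCc2ccccc2)c(OC)c1 | starting material
7 | tert-butyl acetate | CC(=O)OC(C)(C)C | starting material
8 | tert-butyl 3-[4-(benzyloxy)-3-methoxyphenyl]-3-oxopropanoate | COc1cc(C(=O)CC(=O)OC(C)(C)C)ccc1OCc1ccccc1 | intermediate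
9 | methyl 3-(benzyloxy)-4-bromo-5-{1-[4-(benzyloxy)-3-methoxyphenyl]-3-tert-butoxy-1,3-dioxopropan-2-yl}benzoate (not isolated) | COC(=O)c1cc(OCc2ccccc2)c(Br)c(C(C(=O)OC(C)(C)C)C(=O)c2ccc(OCc3ccccc3)c(OC)c2)c1 | intermediate
10 | 3-tert-butyl 5-methyl 7-(benzyloxy)-2-[4-(benzyloxy)-3-methoxyphenyl]-1-benzofuran-3,5-dicarboxylate | COC(=O)c1cc(OCc2ccccc2)c2oc(-c3ccc(OCc4ccccc4)c(OC)c3)c(C(=O)OC(C)(C)C)c2c1 | intermediate
11 | 7-(benzyloxy)-2-[4-(benzyloxy)-3-methoxyphenyl]-5-(methoxycarbonyl)-1-benzofuran-3-carboxylic acid | COC(=O)c1cc(OCc2ccccc2)c2oc(-c3ccc(OCc4ccccc4)c(OC)c3)c(C(=O)O)c2c1 | intermediate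
12 | (2R,3S)-7-(benzyloxy)-2-[4-(benzyloxy)-3-methoxyphenyl]-5-(methoxycarbonyl)-2,3-dihydro-1-benzofuran-3-carboxylic acid (cis) | COc1cc([C@@H]2Oc3c(OCc4ccccc4)cc(C(=O)OC)cc3[C@@H]2C(=O)O)ccc1OCc1ccccc1 | intermediate
13 | dimethyl (2R,3S)-7-(benzyloxy)-2-[4-(benzyloxy)-3-methoxyphenyl]-2,3-dihydro-1-benzofuran-3,5-dicarboxylate (cis, not isolated) | COc1cc([C@@H]2Oc3c(OCc4ccccc4)cc(C(=O)OC)cc3[C@@H]2C(=O)OC)ccc1OCc1ccccc1 | intermediate
14 | dimethyl (2R,3R)-7-(benzyloxy)-2-[4-(benzyloxy)-3-methoxyphenyl]-2,3-dihydro-1-benzofuran-3,5-dicarboxylate (trans) | COc1cc([C@@H]2Oc3c(OCc4ccccc4)cc(C(=O)OC)cc3[C@H]2C(=O)OC)ccc1OCc1ccccc1 | intermediate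
15 | [(2R,3S)-7-(benzyloxy)-2-[4-(benzyloxy)-3-methoxyphenyl]-2,3-dihydro-1-benzofuran-3,5-diyl]dimethanol | COc1cc([C@@H]2Oc3c(OCc4ccccc4)cc(CO)cc3[C@H]2CO)ccc1OCc1ccccc1 | intermediate
16 | (2R,3S)-7-(benzyloxy)-2-[4-(benzyloxy)-3-methoxyphenyl]-3-(hydroxymethyl)-2,3-dihydro-1-benzofuran-5-carbaldehyde | COc1cc([C@@H]2Oc3c(OCc4ccccc4)cc(C=O)cc3[C@H]2CO)ccc1OCc1ccccc1 | intermediate
17 | 1-[2,4-bis(benzyloxy)-6-hydroxyphenyl]ethanone | CC(=O)c1c(O)cc(OCc2ccccc2)cc1OCc1ccccc1 | starting material
18 | (E)-1-[2,4-bis(benzyloxy)-6-hydroxyphenyl]-3-[(2R,3S)-7-(benzyloxy)-2-[4-(benzyloxy)-3-methoxyphenyl]-3-(hydroxymethyl)-2,3-dihydro-1-benzofuran-5-yl]prop-2-en-1-one | COc1cc([C@@H]2Oc3c(OCc4ccccc4)cc(/C=C/C(=O)c4c(O)cc(OCc5ccccc5)cc4OCc4ccccc4)cc3[C@H]2CO)ccc1OCc1ccccc1 | intermediate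
19 | 5,7-bis(benzyloxy)-2-[(2R,3S)-7-(benzyloxy)-2-[4-(benzyloxy)-3-methoxyphenyl]-3-(hydroxymethyl)-2,3-dihydro-1-benzofuran-5-yl]-3-hydroxy-2,3-dihydro-4H-chromen-4-one (isomer mixture at the two transient pyranone centres, not isolated) | COc1cc([C@@H]2Oc3c(OCc4ccccc4)cc(C4Oc5cc(OCc6ccccc6)cc(OCc6ccccc6)c5C(=O)C4O)cc3[C@H]2CO)ccc1OCc1ccccc1 | intermediate
20 | 5,7-bis(benzyloxy)-2-[(2R,3S)-7-(benzyloxy)-2-[4-(benzyloxy)-3-methoxyphenyl]-3-(hydroxymethyl)-2,3-dihydro-1-benzofuran-5-yl]-3-hydroxy-4H-chromen-4-one | COc1cc([C@@H]2Oc3c(OCc4ccccc4)cc(-c4oc5cc(OCc6ccccc6)cc(OCc6ccccc6)c5c(=O)c4O)cc3[C@H]2CO)ccc1OCc1ccccc1 | intermediate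
21 | 2,3-dehydrosilychristin, 3,5,7-trihydroxy-2-[(2R,3S)-7-hydroxy-2-(4-hydroxy-3-methoxyphenyl)-3-(hydroxymethyl)-2,3-dihydro-1-benzofuran-5-yl]-4H-chromen-4-one | COc1cc([C@@H]2Oc3c(O)cc(-c4oc5cc(O)cc(O)c5c(=O)c4O)cc3[C@H]2CO)ccc1O | target

**Step count:** 13 steps in total. The longest linear sequence is 12 steps (1–3 and 5–13).

**Steps most likely to fail**

Step 7 (Proposed new method). The risk is slow or facially unselective hydrogen delivery to the tetrasubstituted, weakly aromatic C2=C3 bond. The fallback replaces asymmetric catalysis by a known dissolving-metal reduction plus resolution and sets out from 10. Magnesium turnings in MeOH/THF reduce the benzofuran-3-carboxylate by electron transfer and protonate the ester enolate to the trans isomer. This gives, as a racemate, 3-tert-butyl 5-methyl (2R,3R)-7-(benzyloxy)-2-[4-(benzyloxy)-3-methoxyphenyl]-2,3-dihydro-1-benzofuran-3,5-dicarboxylate F1 and its (2S,3S) mirror image F2. Preparative chromatography on a chiral stationary phase isolates F1. LiAlH4 in THF then reduces both ester groups of F1 to diol 15, where the route is rejoined, so steps 6–8 are not needed.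

Step 12. The risk is closure of the intermediate chalcone epoxide at the α-carbon (5-exo), which leads to aurone formation and is favoured by the 6′-benzyloxy group. The fallback sets out from chalcone 18. Iodine-catalysed oxidative cyclisation in DMSO at 120 °C gives the flavone 5,7-bis(benzyloxy)-2-[(2R,3S)-7-(benzyloxy)-2-[4-(benzyloxy)-3-methoxyphenyl]-3-(hydroxymethyl)-2,3-dihydro-1-benzofuran-5-yl]-4H-chromen-4-one F3. Dimethyldioxirane (acetone/CH2Cl2, 0 °C) epoxidises its C2=C3 bond to the 2,3-epoxyflavanone F4. A trace of TsOH opens F4 and tautomerises it to the 3-hydroxyflavone 20, where the route is rejoined.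

Step 5. The risk is retro-Claisen loss of the aroyl group from the C-arylated intermediate before the slow O-arylation at the doubly flanked C7a–Br bond. The fallback sets out from 5 and 8, separates the two bond formations and moves the second to palladium. CuI/2-picolinic acid with Cs2CO3 in dioxane at 50 °C stops at the C-arylated β-keto ester 9, which is isolated. Pd-catalysed intramolecular O-arylation of its enolate (Pd2(dba)3, t-BuXPhos, Cs2CO3, toluene, 100 °C) then closes the ring to 10, where the route is rejoined. This fallback makes no compound outside the list (F0).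

**Further compounds**
F1 | step 7 | 3-tert-butyl 5-methyl (2R,3R)-7-(benzyloxy)-2-[4-(benzyloxy)-3-methoxyphenyl]-2,3-dihydro-1-benzofuran-3,5-dicarboxylate | COc1cc([C@@H]2Oc3c(OCc4ccccc4)cc(C(=O)OC)cc3[C@H]2C(=O)OC(C)(C)C)ccc1OCc1ccccc1
F2 | step 7 | 3-tert-butyl 5-methyl (2S,3S)-7-(benzyloxy)-2-[4-(benzyloxy)-3-methoxyphenyl]-2,3-dihydro-1-benzofuran-3,5-dicarboxylate | COc1cc([C@H]2Oc3c(OCc4ccccc4)cc(C(=O)OC)cc3[C@@H]2C(=O)OC(C)(C)C)ccc1OCc1ccccc1
F3 | step 12 | 5,7-bis(benzyloxy)-2-[(2R,3S)-7-(benzyloxy)-2-[4-(benzyloxy)-3-methoxyphenyl]-3-(hydroxymethyl)-2,3-dihydro-1-benzofuran-5-yl]-4H-chromen-4-one | COc1cc([C@@H]2Oc3c(OCc4ccccc4)cc(-c4cc(=O)c5c(OCc6ccccc6)cc(OCc6ccccc6)cc5o4)cc3[C@H]2CO)ccc1OCc1ccccc1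
F4 | step 12 | 2,3-epoxide of F3 (2,3-epoxyflavanone, isomer mixture at the epoxide carbons) | COc1cc([C@@H]2Oc3c(OCc4ccccc4)cc(C45OC4C(=O)c4c(OCc6ccccc6)cc(OCc6ccccc6)cc4O5)cc3[C@H]2CO)ccc1OCc1ccccc1
F0 | step 5 | none | none
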